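**Retrosynthetic overview**
- The target is apigenin carrying a 4-hydroxybenzyl group on C8, so the only disconnection is the bond between C8 of ring A and the benzylic CH2.
- The route rests on the C8–H position of ring A: it lies between O1 and the C7 hydroxyl of a phloroglucinol-type ring (oxygen donors at O1, C5 and C7) and is free and strongly nucleophilic.
- The electrophile is the para-quinone methide formed in the flask from 4-hydroxybenzyl alcohol under acid catalysis.
- No ring is formed: rings A, B and C of the flavone and the benzyl arene are bought intact, and no protecting group is used.

Key step: step 1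

**Step 1**
Reactants: 1 apigenin; 2 4-hydroxybenzyl alcohol
Product: 4 8-(4-hydroxybenzyl)apigenin, via para-quinone methide 3 (not isolated)
Conditions: Sc(OTf)3 (10 mol %), 1,4-dioxane, 90 °C, slow addition of 2 (0.8 equiv) to 1; reversed-phase chromatography (C18, MeOH–H2O)
Reagents that add atoms: none
Why: Friedel–Crafts hydroxybenzylation, a known reaction of phloroglucinol-type arenes and 5,7-dihydroxyflavonoids with hydroxybenzyl alcohols: Sc(OTf)3 assists loss of water from 2, the para-hydroxyl pushing out the benzylic oxygen to give quinone methide 3 (or its O-coordinated, cation-like form). C8 of ring A of 1 adds to the exocyclic CH2 of 3 in a 1,6-addition (vinylogous Michael addition) that rearomatises the benzyl ring, and loss of the C8 proton from the ring A cyclohexadienone restores the flavone. No ring is closed and no stereocentre is created. The step needs C-alkylation over O-alkylation, ring A over rings B and C, C8 over C6 and one benzylation instead of two: O-benzylation by 3 is reversible under acid and should drain into the C–C product, ring A carries three oxygen donors (O1, C5–OH, C7–OH) whereas ring B has one and is conjugated to the pyranone, and C8 is the site that carbon electrophiles such as Mannich iminium ions take first in 5,7-dihydroxyflavones, being para to the C5 hydroxyl (chelated to C4=O) and flanked by only one hydroxyl. Keeping 2 limiting and dilute by slow addition should hold back both a second benzylation at C6 and self-condensation of 3 with 2. Any 6-benzyl isomer and 6,8-dibenzyl compound should be removed by the chromatography with recovery of unreacted 1, and the site of attachment should be confirmed by HMBC correlations from the benzylic CH2 to C7, C8 and C8a.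

**Compound list**
1 | apigenin (5,7-dihydroxy-2-(4-hydroxyphenyl)-4H-chromen-4-one) | O=c1cc(-c2ccc(O)cc2)oc2cc(O)cc(O)c12 | starting material
2 | 4-hydroxybenzyl alcohol | OCc1ccc(O)cc1 | starting material
3 | para-quinone methide (4-methylidenecyclohexa-2,5-dien-1-one) | C=C1C=CC(=O)C=C1 | intermediate
4 | 8-(4-hydroxybenzyl)apigenin (5,7-dihydroxy-8-(4-hydroxybenzyl)-2-(4-hydroxyphenyl)-4H-chromen-4-one) | O=c1cc(-c2ccc(O)cc2)oc2c(Cc3ccc(O)cc3)c(O)cc(O)c12 | target

**Total step count:** 1
**Longest linear sequence:** 1 step

**Steps most likely to fail**
The route has a single step, so only step 1 can be named.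

Step 1. Three processes may spoil it:
- Attack of the quinone methide at C6 may compete with attack at C8 to a degree that makes separation of the regioisomers impractical.
- The product may be benzylated a second time at C6.
- Compound 2 may be consumed by self-condensation while poorly soluble 1 stays out of solution.

Fallback (sets out from 1, comes back to the route at 4). The C8–CH2 bond is made by cross-coupling at a pre-installed C8 halide instead of by Friedel–Crafts attack.
- Apigenin 1 is permethylated (Me2SO4 in excess, K2CO3, acetone, reflux) to 5,7,4'-trimethoxyflavone F1.
- With the C5 oxygen capped as its methyl ether, electrophilic iodination (I2, CF3CO2Ag, CH2Cl2, rt) should go to C8 and give 8-iodo-5,7,4'-trimethoxyflavone F2.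
- Negishi coupling of F2 with commercial 4-methoxybenzylzinc chloride (Pd(OAc)2, SPhos, THF, 50 °C) should give 8-(4-methoxybenzyl)-5,7,4'-trimethoxyflavone F3. The position of the benzyl group is fixed by the iodide, and neither dibenzylation nor quinone methide oligomerisation can occur.
- Cleavage of all four methyl ethers (BBr3 in excess, CH2Cl2, −78 °C to rt) should deliver 4. The low-temperature Lewis-acid conditions are chosen to avoid the ring-opening isomerisation (Wessely–Moser rearrangement) that hot mineral acid can cause in 5,7-dihydroxyflavones.

**Further compounds**
F1 | step 1 | 5,7,4'-trimethoxyflavone | O=c1cc(-c2ccc(OC)cc2)oc2cc(OC)cc(OC)c12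
F2 | step 1 | 8-iodo-5,7,4'-trimethoxyflavone | O=c1cc(-c2ccc(OC)cc2)oc2c(I)c(OC)cc(OC)c12
F3 | step 1 | 8-(4-methoxybenzyl)-5,7,4'-trimethoxyflavone | O=c1cc(-c2ccc(OC)cc2)oc2c(Cc3ccc(OC)cc3)c(OC)cc(OC)c12
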